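**Retrosynthetic overview**

1. The plan rests on the cyclohexane ring C1–C6. The quaternary carbinol C1 (OH, C7) lies para to C4 (Me, Br), and the vicinal C4–Br/C5–Cl pair masks a C4=C5 alkene, so the ring is the adduct of isoprene with a 2-oxyacrolein.
2. Chain: C7=CH2 comes from methylenation of a C7 ketone; C8–C9 comes from a boron aldol of the C7 methyl ketone with 3-methylbut-2-enal (sets C9).
3. Halides: C4–Br comes from bromide opening of a C1–O–C4 bridged chloro-ether; the ether and C5–Cl come from chloroetherification of the C1 hydroxyl onto C4=C5 (C4 and C5 set from C1).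
4. Ring (the only ring, formed once): C1–C6 and C2–C3 come from a catalytic enantioselective [4+2] of isoprene with 2-(benzoyloxy)acrolein (sets C1). The dienophile comes from the enol benzoate of 2,2-dimethyl-1,3-dioxan-5-one by loss of acetone.

Key step: step 3

Remark: the antipode of the Diels–Alder catalyst named below is assumed to give the configuration drawn (1R); should the sense prove opposite, the mirror-image catalyst is used and nothing else changes. For Ipc2BCl, the antipode that furnishes 9S is the one used. Target numbering (C1 carbinol, C4 Me/Br, C5 Cl, chain C7–C11) is used in all names.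

**Route**

Step 1
Reactants: 1 2,2-dimethyl-1,3-dioxan-5-one; 2 benzoyl chloride
Product: 4 2,2-dimethyl-4H-1,3-dioxin-5-yl benzoate, via potassium enolate 3 (not isolated)
Conditions: KHMDS, THF, −78 °C; then 2, −78 → 0 °C
Reagents that add atoms: none
Why: O-acylation of a potassium enolate by an acid chloride (enol ester formation); the ketone is symmetrical, so only one enolate can form.

Step 2
Reactants: 4 2,2-dimethyl-4H-1,3-dioxin-5-yl benzoate
Product: 5 2-(benzoyloxy)acrolein
Conditions: PhMe, 110 °C
Reagents that add atoms: none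
Why: Thermal retro-hetero-Diels–Alder cycloreversion of the 4H-1,3-dioxin expels acetone and leaves the 2-acyloxy enal.

Step 3
Reactants: 5 2-(benzoyloxy)acrolein; 6 isoprene
Product: 9 (R)-1-formyl-4-methylcyclohex-3-en-1-yl benzoate, via dienophile iminium ion 7 (not isolated), via cycloadduct iminium ion 8 (not isolated)
Conditions: 6 (4 equiv), (R,R)-triamine (2R)-N1-[(2R)-4-methyl-1-(pyrrolidin-1-yl)pentan-2-yl]-3-phenylpropane-1,2-diamine (10 mol %), C6F5SO3H (27.5 mol %), EtNO2, trace H2O, rt
Reagents that add atoms: none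
Why: The primary amine of the catalyst condenses with 5 to the iminium ion 7, whose lowered LUMO undergoes a concerted, asynchronous, suprafacial [4+2] cycloaddition with isoprene, and hydrolysis of the adduct iminium 8 returns the amine; the closest known reaction type is the ammonium-salt-catalysed enantioselective Diels–Alder reaction of α-acyloxyacroleins with simple dienes. The cyclohexene ring is closed intermolecularly by cycloaddition, C2–C3 forming ahead of C1–C6. C1, the only new stereocentre, is set by the catalyst: the acyloxy carbonyl is held by hydrogen bonding to the ammonium groups, which fixes the iminium geometry so that the benzyl arm screens one enantioface of the dienophile. The step needs para regioselectivity and enantioface selectivity. The first is secured by the larger HOMO coefficient at the CH2 terminus next to the methyl-bearing carbon of isoprene, which pairs with the β-carbon of the iminium; the second is secured by the catalyst. No endo/exo question arises, since the diene has no terminal substituent.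

Step 4
Reactants: 9 (R)-1-formyl-4-methylcyclohex-3-en-1-yl benzoate
Product: 11 (1R)-1-(1-hydroxyethyl)-4-methylcyclohex-3-en-1-ol (carbinol epimers), via bromomagnesium alkoxide of the mono-adduct 10 (not isolated)
Conditions: MeMgBr (4 equiv), THF, −78 °C → rt; aq. NH4Cl
Reagents that add atoms: methylmagnesium bromide, C[Mg]Br
Why: Grignard 1,2-addition to the aldehyde installs C8, and the excess reagent then cleaves the benzoate (ester to tertiary carbinol), freeing the C1 hydroxyl; the new carbinol centre is oxidised in the next step and C1, being quaternary, cannot epimerise.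

Step 5
Reactants: 11 (1R)-1-(1-hydroxyethyl)-4-methylcyclohex-3-en-1-ol
Product: 12 (R)-1-(1-hydroxy-4-methylcyclohex-3-en-1-yl)ethan-1-one
Conditions: IBX, DMSO, rt
Reagents that add atoms: none
Why: IBX oxidation of the secondary alcohol of a 1,2-diol to the α-ketol without glycol cleavage; the tertiary hydroxyl and the alkene are inert.

Step 6
Reactants: 12 (R)-1-(1-hydroxy-4-methylcyclohex-3-en-1-yl)ethan-1-one
Product: 13 1-[(1R,4S,5S)-5-chloro-4-methyl-7-oxabicyclo[2.2.1]heptan-1-yl]ethan-1-one (Cl anti to the oxygen bridge)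
Conditions: NCS, (CF3)2CHOH, 0 °C → rt
Reagents that add atoms: N-chlorosuccinimide, O=C1CCC(=O)N1Cl
Why: Chloroetherification (halocyclisation): the alkene takes Cl+ at C5 and the C1 hydroxyl captures the developing tertiary C4 cation across the ring in a boat conformation, which is possible only anti to chlorine, so the oxygen bridge lies on the hydroxyl face and C5–Cl is set anti to it (Markovnikov, anti addition), fixing C4 and C5 relative to C1.

Step 7
Reactants: 13 1-[(1R,4S,5S)-5-chloro-4-methyl-7-oxabicyclo[2.2.1]heptan-1-yl]ethan-1-one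
Product: 15 1-[(1R,4S,5S)-4-bromo-5-chloro-1-hydroxy-4-methylcyclohexyl]ethan-1-one, via O-dibromoboryl ether 14 (not isolated)
Conditions: BBr3, CH2Cl2, −78 → −20 °C; H2O
Reagents that add atoms: boron tribromide, BrB(Br)Br
Why: Lewis-acid cleavage of a di-tertiary bridged ether by BBr3: ionisation is possible only at C4–O because a cation at C1 would sit next to the ketone, the endo C5 chlorine lies antiperiplanar to the breaking bond and bridges the cation as a chloronium ion, and bromide should therefore enter C4 anti to chlorine, on the face the oxygen left (net retention at C4, Br trans to Cl), while the C1 oxygen stays bound to boron and cannot re-close.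

Step 8
Reactants: 15 1-[(1R,4S,5S)-4-bromo-5-chloro-1-hydroxy-4-methylcyclohexyl]ethan-1-one
Product: 16 1-[(1R,4S,5S)-4-bromo-5-chloro-4-methyl-1-(triethylsilyloxy)cyclohexyl]ethan-1-one
Conditions: TESOTf, 2,6-lutidine, CH2Cl2, −78 °C
Reagents that add atoms: triethylsilyl trifluoromethanesulfonate, CC[Si](CC)(CC)OS(=O)(=O)C(F)(F)F
Why: Silylation of the hindered tertiary alcohol with a silyl triflate and a non-nucleophilic base; this blocks the C1 oxygen from re-forming the ether by displacing the ionisable C4 bromide and keeps it out of the boron chemistry of step 9.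

Step 9
Reactants: 16 1-[(1R,4S,5S)-4-bromo-5-chloro-4-methyl-1-(triethylsilyloxy)cyclohexyl]ethan-1-one; 17 3-methylbut-2-enal
Product: 20 (3S)-1-[(1R,4S,5S)-4-bromo-5-chloro-4-methyl-1-(triethylsilyloxy)cyclohexyl]-3-hydroxy-5-methylhex-4-en-1-one, via boron enolate 18 (not isolated), via boron aldolate 19 (not isolated)
Conditions: Ipc2BCl (the enantiomer that gives the (S)-alcohol at C9), Et3N, Et2O, 0 °C; 17, −78 → −20 °C; H2O2, MeOH, pH 7 buffer, 0 °C
Reagents that add atoms: none
Why: Paterson boron aldol of a methyl ketone: only the methyl group can be enolised (C1 is quaternary), and the chair-like transition state of the diisopinocampheylboron enolate is expected, with the appropriate reagent enantiomer, to direct attack to the si face of the aldehyde, giving 9S; the C9 epimer is a diastereomer and should be separable.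

Step 10
Reactants: 20 (3S)-1-[(1R,4S,5S)-4-bromo-5-chloro-4-methyl-1-(triethylsilyloxy)cyclohexyl]-3-hydroxy-5-methylhex-4-en-1-one
Product: 21 (3S)-1-[(1R,4S,5S)-4-bromo-5-chloro-4-methyl-1-(triethylsilyloxy)cyclohexyl]-5-methyl-3-(triethylsilyloxy)hex-4-en-1-one
Conditions: TESOTf, 2,6-lutidine, CH2Cl2, −78 °C
Reagents that add atoms: triethylsilyl trifluoromethanesulfonate, CC[Si](CC)(CC)OS(=O)(=O)C(F)(F)F
Why: Low-temperature silylation of the secondary allylic alcohol, fast enough to outrun retro-aldol cleavage, protects C9–OH for the methylenation.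

Step 11
Reactants: 21 (3S)-1-[(1R,4S,5S)-4-bromo-5-chloro-4-methyl-1-(triethylsilyloxy)cyclohexyl]-5-methyl-3-(triethylsilyloxy)hex-4-en-1-one
Product: 22 triethyl({(1R,4S,5S)-4-bromo-5-chloro-4-methyl-1-[(4S)-6-methyl-4-(triethylsilyloxy)hepta-1,5-dien-2-yl]cyclohexyl}oxy)silane
Conditions: Cp2TiMe2, PhMe/THF, 65 °C, dark
Reagents that add atoms: dimethyltitanocene (Petasis reagent), [CH3-].[CH3-].[Ti+4].c1cc[cH-]c1.c1cc[cH-]c1
Why: Petasis methylenation: Cp2Ti=CH2 formed on heating converts the hindered, enolisable ketone into the 1,1-disubstituted alkene through an oxatitanacyclobutane under non-basic conditions, which should spare the tertiary bromide and avoid β-elimination of the silyloxy group.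

Step 12
Reactants: 22 triethyl({(1R,4S,5S)-4-bromo-5-chloro-4-methyl-1-[(4S)-6-methyl-4-(triethylsilyloxy)hepta-1,5-dien-2-yl]cyclohexyl}oxy)silane
Product: 23 (1R,4S,5S)-4-bromo-5-chloro-1-[(4S)-4-hydroxy-6-methylhepta-1,5-dien-2-yl]-4-methylcyclohexan-1-ol (target)
Conditions: HF·pyridine, pyridine, THF, 0 °C → rt
Reagents that add atoms: none
Why: Buffered fluoride cleavage of both triethylsilyl ethers should leave the tertiary bromide and the two allylic alcohols untouched; no stereocentre is affected.

**Compound list**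

1 | 2,2-dimethyl-1,3-dioxan-5-one | CC1(C)OCC(=O)CO1 | starting material
2 | benzoyl chloride | O=C(Cl)c1ccccc1 | starting material
3 | potassium 2,2-dimethyl-4H-1,3-dioxin-5-olate | CC1(C)OCC([O-])=CO1.[K+] | intermediate
4 | 2,2-dimethyl-4H-1,3-dioxin-5-yl benzoate | CC1(C)OCC(OC(=O)c2ccccc2)=CO1 | intermediate
5 | 2-(benzoyloxy)acrolein | C=C(OC(=O)c1ccccc1)C=O | intermediate
6 | isoprene | C=CC(C)=C | starting material
7 | iminium ion of 5 with the catalyst primary amine (pentafluorobenzenesulfonate) | C=C(OC(=O)c1ccccc1)C=[NH+][C@H](Cc1ccccc1)CN[C@H](CC(C)C)CN1CCCC1.[O-]S(=O)(=O)c1c(F)c(F)c(F)c(F)c1F | intermediate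
8 | iminium ion of cycloadduct 9 with the catalyst primary amine (pentafluorobenzenesulfonate) | C(=[NH+][C@H](Cc1ccccc1)CN[C@H](CC(C)C)CN1CCCC1)[C@@]1(OC(=O)c2ccccc2)CCC(C)=CC1.[O-]S(=O)(=O)c1c(F)c(F)c(F)c(F)c1F | intermediate
9 | (R)-1-formyl-4-methylcyclohex-3-en-1-yl benzoate | O=C[C@@]1(OC(=O)c2ccccc2)CCC(C)=CC1 | intermediate
10 | bromomagnesium alkoxide of (1R)-1-(1-hydroxyethyl)-4-methylcyclohex-3-en-1-yl benzoate | CC(O[Mg]Br)[C@@]1(OC(=O)c2ccccc2)CCC(C)=CC1 | intermediate
11 | (1R)-1-(1-hydroxyethyl)-4-methylcyclohex-3-en-1-ol | CC(O)[C@@]1(O)CCC(C)=CC1 | intermediate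
12 | (R)-1-(1-hydroxy-4-methylcyclohex-3-en-1-yl)ethan-1-one | CC(=O)[C@@]1(O)CCC(C)=CC1 | intermediate
13 | 1-[(1R,4S,5S)-5-chloro-4-methyl-7-oxabicyclo[2.2.1]heptan-1-yl]ethan-1-one | CC(=O)[C@@]1(O2)CC[C@@]2(C)[C@@H](Cl)C1 | intermediate
14 | {[(1R,4S,5S)-1-acetyl-4-bromo-5-chloro-4-methylcyclohexyl]oxy}dibromoborane | CC(=O)[C@@]1(OB(Br)Br)CC[C@](C)(Br)[C@@H](Cl)C1 | intermediate
15 | 1-[(1R,4S,5S)-4-bromo-5-chloro-1-hydroxy-4-methylcyclohexyl]ethan-1-one | CC(=O)[C@@]1(O)CC[C@](C)(Br)[C@@H](Cl)C1 | intermediate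
16 | 1-[(1R,4S,5S)-4-bromo-5-chloro-4-methyl-1-(triethylsilyloxy)cyclohexyl]ethan-1-one | CC(=O)[C@@]1(O[Si](CC)(CC)CC)CC[C@](C)(Br)[C@@H](Cl)C1 | intermediate
17 | 3-methylbut-2-enal | CC(C)=CC=O | starting material
18 | diisopinocampheylboron enolate of 16 (Ipc ligands written without stereodescriptors here and in 19) | C=C(OB(C2CC3CC(C2C)C3(C)C)C2CC3CC(C2C)C3(C)C)[C@@]1(O[Si](CC)(CC)CC)CC[C@](C)(Br)[C@@H](Cl)C1 | intermediate
19 | diisopinocampheylboron aldolate of 20 | O=C(C[C@H](OB(C2CC3CC(C2C)C3(C)C)C2CC3CC(C2C)C3(C)C)C=C(C)C)[C@@]1(O[Si](CC)(CC)CC)CC[C@](C)(Br)[C@@H](Cl)C1 | intermediate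
20 | (3S)-1-[(1R,4S,5S)-4-bromo-5-chloro-4-methyl-1-(triethylsilyloxy)cyclohexyl]-3-hydroxy-5-methylhex-4-en-1-one | O=C(C[C@H](O)C=C(C)C)[C@@]1(O[Si](CC)(CC)CC)CC[C@](C)(Br)[C@@H](Cl)C1 | intermediate
21 | (3S)-1-[(1R,4S,5S)-4-bromo-5-chloro-4-methyl-1-(triethylsilyloxy)cyclohexyl]-5-methyl-3-(triethylsilyloxy)hex-4-en-1-one | O=C(C[C@H](O[Si](CC)(CC)CC)C=C(C)C)[C@@]1(O[Si](CC)(CC)CC)CC[C@](C)(Br)[C@@H](Cl)C1 | intermediate
22 | triethyl({(1R,4S,5S)-4-bromo-5-chloro-4-methyl-1-[(4S)-6-methyl-4-(triethylsilyloxy)hepta-1,5-dien-2-yl]cyclohexyl}oxy)silane | C=C(C[C@H](O[Si](CC)(CC)CC)C=C(C)C)[C@@]1(O[Si](CC)(CC)CC)CC[C@](C)(Br)[C@@H](Cl)C1 | intermediate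
23 | (1R,4S,5S)-4-bromo-5-chloro-1-[(4S)-4-hydroxy-6-methylhepta-1,5-dien-2-yl]-4-methylcyclohexan-1-ol | C=C(C[C@H](O)C=C(C)C)[C@@]1(O)CC[C@](C)(Br)[C@@H](Cl)C1 | target

**Totals**

Total step count: 12. Longest linear sequence: 12 steps (1 → 23); isoprene and 3-methylbut-2-enal each enter in a single step.

**Steps most likely to fail**

Step 7 (bromide opening of the bridged ether). The C4 cation may lose a proton (E1) instead of taking bromide, or bromide may enter on the wrong face if chlorine bridging is weak, giving the C4 epimer. Fallback, from 12 back to 15: hydroxyl-directed epoxidation of 12 (VO(acac)2, t-BuOOH, CH2Cl2) should give 1-[(1R,4S,5R)-4,5-epoxy-1-hydroxy-4-methylcyclohexyl]ethan-1-one F1, with the epoxide cis to the C1 hydroxyl. SN2-type opening by chloride at the less substituted C5 (LiCl, AcOH, THF) should then give the trans-chlorohydrin 1-[(1R,4S,5S)-5-chloro-1,4-dihydroxy-4-methylcyclohexyl]ethan-1-one F2, in which C5–Cl and the C4 oxygen already have the target configuration. Treatment of F2 with HBr converts the tertiary C4 alcohol into the bromide with retention through participation of the anti chlorine (the classical neighbouring-halogen course; the α-keto C1 alcohol does not ionise), returning to the route at 15.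

Step 6 (chloroetherification). Capture of the chloronium ion by the weakly nucleophilic, hydrogen-bonded α-ketol hydroxyl may be outrun by loss of an allylic proton (ene-type chlorination) or by attack of the acetyl oxygen from the opposite face. Fallback, from 11 back to 13: selective acetylation of the secondary alcohol of 11 (Ac2O, pyridine, 0 °C) gives 1-[(1R)-1-hydroxy-4-methylcyclohex-3-en-1-yl]ethyl acetate F3, whose tertiary hydroxyl is an ordinary alcohol with no neighbouring carbonyl. Chloroetherification (NCS, (CF3)2CHOH) gives 1-[(1R,4S,5S)-5-chloro-4-methyl-7-oxabicyclo[2.2.1]heptan-1-yl]ethyl acetate F4. Methanolysis (K2CO3, MeOH) gives 1-[(1R,4S,5S)-5-chloro-4-methyl-7-oxabicyclo[2.2.1]heptan-1-yl]ethan-1-ol F5, and IBX oxidation returns to the route at 13.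

Step 9 (boron aldol). Facial selectivity at the aldehyde may be poor if the reagent control of the isopinocampheyl ligands is mismatched with the α-silyloxy quaternary centre. Fallback, from 16 back to 20: soft enolisation of 16 (TMSOTf, Et3N, CH2Cl2, 0 °C) gives the enol silane triethyl({(1R,4S,5S)-4-bromo-5-chloro-4-methyl-1-[1-(trimethylsilyloxy)ethenyl]cyclohexyl}oxy)silane F6. A catalytic enantioselective Mukaiyama aldol with 17 (SiCl4, chiral bisphosphoramide Lewis base, i-Pr2NEt, CH2Cl2, −78 °C; aqueous work-up) places stereocontrol in the catalyst and returns to the route at 20.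

**Further compounds**

F1 | step 7 | 1-[(1R,4S,5R)-4,5-epoxy-1-hydroxy-4-methylcyclohexyl]ethan-1-one | CC(=O)[C@@]1(O)CC[C@]2(C)O[C@@H]2C1
F2 | step 7 | 1-[(1R,4S,5S)-5-chloro-1,4-dihydroxy-4-methylcyclohexyl]ethan-1-one | CC(=O)[C@@]1(O)CC[C@](C)(O)[C@@H](Cl)C1
F3 | step 6 | 1-[(1R)-1-hydroxy-4-methylcyclohex-3-en-1-yl]ethyl acetate | CC(OC(C)=O)[C@@]1(O)CCC(C)=CC1
F4 | step 6 | 1-[(1R,4S,5S)-5-chloro-4-methyl-7-oxabicyclo[2.2.1]heptan-1-yl]ethyl acetate | CC(OC(C)=O)[C@@]1(O2)CC[C@@]2(C)[C@@H](Cl)C1
F5 | step 6 | 1-[(1R,4S,5S)-5-chloro-4-methyl-7-oxabicyclo[2.2.1]heptan-1-yl]ethan-1-ol | CC(O)[C@@]1(O2)CC[C@@]2(C)[C@@H](Cl)C1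
F6 | step 9 | triethyl({(1R,4S,5S)-4-bromo-5-chloro-4-methyl-1-[1-(trimethylsilyloxy)ethenyl]cyclohexyl}oxy)silane | C=C(O[Si](C)(C)C)[C@@]1(O[Si](CC)(CC)CC)CC[C@](C)(Br)[C@@H](Cl)C1
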